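## Analysis of the target

Target 28 is a biphenyl made of two catechol rings. Ring A carries its chain at C1, hydroxyls at C3 and C4 and the biaryl bond at C5; ring B carries the biaryl bond at C1, its chain at C2 and hydroxyls at C4 and C5. Each chain is an unbranched run of eight methylene groups ending in a ketone whose carbonyl carbon sits on C2 of a resorcinol ring (rings C and D), between the two hydroxyl-bearing carbons. There is no stereocentre, and the biaryl axis has only two ortho substituents (the C4 hydroxyl of ring A and the chain of ring B), so rotation is fast and no stereochemical element has to be controlled. The sensitive groups are the two catechols, which oxidise easily to ortho-quinones once free, the four resorcinol hydroxyls and the two aryl ketones; all eight phenols are therefore unveiled only at the end. Three things make the synthesis hard: the two arms are constitutionally different (one meta, one ortho to the biaryl bond), the chains offer no functional handle between arene and ketone, and the 2-acylresorcinol pattern is not what electrophilic acylation of a resorcinol gives, since that goes to C4. The strategy rests on rings C and D: going round each ring one meets C–OH, the acyl-bearing carbon, C–OH and then three adjacent CH groups. This is a two-carbon oxygenated alkyne (acyl-bearing carbon and one C–O) joined to a four-carbon vinylketene (the other C–O as the ketene carbonyl carbon, then the three CH).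

## Retrosynthetic reasoning

**28 to 27.** The four O–CH3 bonds of the catechol ethers are cut last. Methyl ethers are chosen because they must survive hydrogenation, organolithium reagents, a silyl triflate and prolonged heating, which benzyl or acetal groups would not all do. The forward step has to remove four methyl ethers with a Lewis acid without touching the two aryl ketones.

**27 to 25 (through 26).** The two O–Si bonds and the C–O bonds of the two dioxolanes are cut. The acyl carbon has to be sp3 and non-electrophilic in 17: a ketone next to the alkyne would reverse the polarisation on which the annulation depends and would not survive the carbanion chemistry that makes 17. Forward, fluoride-induced desilylation and acid hydrolysis are run in one flask.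

**25 to 17 and two molecules of 20.** In each of rings C and D the bonds C(OH)–C(ketal-bearing) and C(OSi)–CH are cut. This returns the two alkyne carbons of each arm of 17 and, per ring, the four carbons of vinylketene 21, which 20 releases on heating; one molecule of 20 is consumed per ring, two in all. The cut is made here because it is the only disconnection of these rings in which the mechanism itself places the acyl-bearing carbon between the two oxygens. It also builds both rings in one operation with every atom of both partners kept. Cutting the aryl–acyl bond instead would hand the problem to directed metalation of a ready-made aromatic ring, which is held in reserve as the fallback. Forward, four pericyclic events per ring have to run twice on one molecule.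

**17 to 14.** The C–O bond at each alkyne terminus and the O–Si bond are cut. Terminal alkynes are easy to make, and oxygen is delivered to the acetylide carbon of 15, two atoms away from the quaternary ketal carbon, so the hindrance that threatens the key step does not affect this one. Forward, ynolate 16 must be silylated on oxygen with a group bulky enough to give a siloxyalkyne that can be isolated and heated.

**14 to 11 (through 13 and 12).** The bond between each future acyl carbon and its alkyne is cut, which leads back to the N-methoxy-N-methyl amide 11 and a two-carbon ethynyl nucleophile that carries a silyl cap. The ketal is put on at the stage of the capped ynone 12 and the cap is removed afterwards in 13. An uncapped ynone would undergo conjugate addition during ketalisation, so the direct two-step variant is unsafe and the extra desilylation is accepted.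

**11 to 4 and 6 (through 10, 9 and 8).** In each chain the bond between the benzylic carbon and its neighbour is cut as an alkene. Ylide 7, from salt 6 and hence from acid 5, olefinates both aldehyde groups of 4 at once. The difference between the two arms is already written into 4, so from here on both arms are handled identically and in the same flask. The carboxyl end of 5 becomes the acyl carbon of the target, and hydrogenation of 8 erases the alkene geometry.

**4 to 2 and 3, and 2 to 1.** The biaryl bond is cut. Bromo aldehydes 1 and 3 are commercial and already carry the oxygenation and the formyl groups of rings A and B in the right places. Boron is placed on 1, because 3 is the better partner for oxidative addition thanks to its ortho formyl group.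

**20 to 18 (through 19).** The four-carbon partner comes from keto acid 18 by bromodecarboxylation and dehydrobromination. This is a side branch of two steps.

## Alternatives that were turned down

Alternative 1: Each chain is cut at the C8=C9 alkene (benzylic carbon and its neighbour), with the whole arm, ketone and ring C or D included, on the phosphorus partner. In the forward key step, two equivalents of keto ylide A2 olefinate tetrabenzyl dialdehyde A3 to give bis(styrene) A1. One catalytic hydrogenation then saturates both alkenes and removes all eight benzyl ethers to give 28.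
- For it: it is the shortest of the four plans (about eight steps), every reaction type is routine, and the final deprotection is neutral, with no Lewis acid on a polyphenol. On step economy and certainty it is stronger than the chosen route.
- Against it: A2 carries its own enolisable ketone. The α-methylene of that ketone is about as acidic as the P–CH2 group, so ylide formation competes with enolisation, and the ylide can condense with the ketone of a second molecule. The two ortho benzyloxy groups shield the ketone, but the protection has to hold twice on one dialdehyde. The final hydrogenation must also spare two aryl ketones while cleaving eight benzyl ethers. Rings C and D are bought ready-made through directed metalation, not constructed.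
- Comparison: the chosen route is about twice as long and contains one step without direct precedent. In exchange, no ketone is present during any carbanion step, and the 1,2,3-pattern of rings C and D is built from C2 and C4 units with regiochemistry fixed by mechanism and without by-product.

Alternative 2: Ring B is cut at the two bonds that join its biaryl carbon and its carbonyl-bearing carbon to their CH neighbours, with ring A held to it through an aryl ester bridge. In the forward key step, the C3=C4 bond of 3-nitrocoumarin A5 undergoes Diels–Alder cycloaddition with diene A6. Base-induced loss of the nitro group and dehydrogenation in the same flask then give benzochromenone A4.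
- For it: the lactone fixes the ortho relation between biaryl bond and chain carbon on ring B, the symmetric diene leaves no regiochemical question, and the nitro group both activates the dienophile and leaves afterwards. As a reaction type this key step is closer to known chemistry than the chosen one.
- Against it: for this target the biaryl bond is not the hard part. It has only two ortho substituents and is made in two steps from commercial 1 and 3. In A4 the two arms differ in length and oxidation level (a lactone carbonyl against a nine-carbon silyl ether), so every later operation is done once per arm and not twice in one flask. The lactone must be opened, the freed phenol protected, the ring-B arm grown by eight carbons, and rings C and D are still missing.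
- Comparison: it is clearly longer than the chosen route. The chosen route spends its complexity-building step on rings C and D, where substitution chemistry fails, and keeps both arms identical from step 4 onwards.

Alternative 3: Each chain is cut in the middle, at C7–C8 counted from the ketone carbon. In the forward key step, co-electrolysis of biaryl bis(propanoic acid) A8 with an excess of keto acid A9 at a platinum anode in partly neutralised alcoholic solution joins the two decarboxylated radicals twice to give octapivalate A7. Ester cleavage then gives 28.
- For it: it is the most convergent plan in carbon terms and forms a bond where polar chemistry has no handle. Both acids are simple and the route is short (seven or eight steps). On step count it is stronger than the chosen route.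
- Against it: radical pairing at the anode is statistical. Homocoupling of the radical derived from A9 is unavoidable and grows with the excess that is needed. The twofold cross-coupling multiplies the statistical loss, and A8 can also couple with itself within or between molecules. Cross-coupled, homocoupled and half-coupled material would all be long-chain pivalates of similar polarity, so A7 would be hard to purify. The electron-rich biaryl sits at the anode at the high potential a Kolbe reaction needs.
- Comparison: the chosen route is longer, but each of its bond-forming steps has one expected constitutional outcome, so incomplete conversion is the main impurity to expect and not a statistical product mixture.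

Key step: step 13

Remark on the chemistry: the Wittig step is expected to give mainly the cis alkenes, so 8 is drawn as (Z,Z); the geometry is of no consequence because step 5 removes it. Intermediates 22 and 24 carry transient sp3 centres and are drawn without configuration. The two arms of 17 react independently in the key step; intermediates 22, 23 and 24 are drawn with both arms at the same stage for brevity.

## Route

Step 1
Reactants: 1 3-bromo-4,5-dimethoxybenzaldehyde
Product: 2 3,4-dimethoxy-5-(4,4,5,5-tetramethyl-1,3,2-dioxaborolan-2-yl)benzaldehyde
Conditions: B2pin2, PdCl2(dppf) (cat.), KOAc, 1,4-dioxane, 90 °C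
Reagents that add atoms: bis(pinacolato)diboron, CC1(C)OB(OC1(C)C)B1OC(C)(C)C(C)(C)O1
Why: Miyaura borylation of an aryl bromide; KOAc is too weak a base to trigger Suzuki homocoupling of the product with unreacted 1, and the aldehyde and methyl ethers are inert.

Step 2
Reactants: 2 3,4-dimethoxy-5-(4,4,5,5-tetramethyl-1,3,2-dioxaborolan-2-yl)benzaldehyde; 3 2-bromo-4,5-dimethoxybenzaldehyde
Product: 4 2',3',4,5-tetramethoxy[1,1'-biphenyl]-2,5'-dicarbaldehyde
Conditions: Pd(OAc)2 (cat.), SPhos, K3PO4, toluene/H2O, 90 °C
Reagents that add atoms: none
Why: Suzuki–Miyaura cross-coupling; the ortho formyl group makes the C–Br bond of 3 prone to oxidative addition, the new biaryl has only two ortho substituents, and the bulky electron-rich biarylphosphine lets coupling outrun protodeboronation of 2.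

Step 3
Reactants: 5 8-bromooctanoic acid
Product: 6 (7-carboxyheptyl)triphenylphosphonium bromide
Conditions: PPh3, MeCN, reflux
Reagents that add atoms: triphenylphosphine, c1ccc(cc1)P(c1ccccc1)c1ccccc1
Why: SN2 quaternisation of the phosphine by an unhindered primary bromide; the free acid does not interfere and the salt crystallises.

Step 4
Reactants: 4 2',3',4,5-tetramethoxy[1,1'-biphenyl]-2,5'-dicarbaldehyde; 6 (7-carboxyheptyl)triphenylphosphonium bromide
Product: 8 (8Z,8'Z)-9,9'-(2',3',4,5-tetramethoxy[1,1'-biphenyl]-2,5'-diyl)bis(non-8-enoic acid), via carboxylate ylide 7 (not isolated)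
Conditions: 6 (2.4 equiv), NaN(SiMe3)2 (4.8 equiv), THF, 0 °C; then 4, −78 °C → rt; aq. HCl
Reagents that add atoms: none
Why: Wittig olefination with a non-stabilised ylide made with two equivalents of base per salt (one for the acid, one for P–CH2); the aldehydes of 4 cannot enolise, the carboxylate is not attacked by the ylide, and the diacid is separated from the phosphine oxide by extraction into aqueous base.

Step 5
Reactants: 8 (8Z,8'Z)-9,9'-(2',3',4,5-tetramethoxy[1,1'-biphenyl]-2,5'-diyl)bis(non-8-enoic acid)
Product: 9 9,9'-(2',3',4,5-tetramethoxy[1,1'-biphenyl]-2,5'-diyl)dinonanoic acid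
Conditions: H2 (1 atm), Pd/C, EtOAc, rt
Reagents that add atoms: none
Why: Heterogeneous catalytic hydrogenation of two 1,2-disubstituted styrene-type alkenes; both double-bond isomers converge on 9, and aryl methyl ethers and carboxylic acids are untouched.

Step 6
Reactants: 9 9,9'-(2',3',4,5-tetramethoxy[1,1'-biphenyl]-2,5'-diyl)dinonanoic acid
Product: 11 9,9'-(2',3',4,5-tetramethoxy[1,1'-biphenyl]-2,5'-diyl)bis(N-methoxy-N-methylnonanamide), via bis(acyl imidazolide) 10 (not isolated)
Conditions: CDI, CH2Cl2, rt; then MeNH(OMe)·HCl, rt
Reagents that add atoms: N,O-dimethylhydroxylamine hydrochloride, CNOC.Cl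
Why: Weinreb amide formation through the acyl imidazolides; both acids are activated under neutral conditions and the imidazole released in the activation frees the amine from its hydrochloride.

Step 7
Reactants: 11 9,9'-(2',3',4,5-tetramethoxy[1,1'-biphenyl]-2,5'-diyl)bis(N-methoxy-N-methylnonanamide)
Product: 12 11,11'-(2',3',4,5-tetramethoxy[1,1'-biphenyl]-2,5'-diyl)bis[1-(trimethylsilyl)undec-1-yn-3-one]
Conditions: Me3SiC≡CH, n-BuLi, THF, −78 °C; then 11, −78 → 0 °C; cold aq. NH4Cl
Reagents that add atoms: (trimethylsilyl)acetylene, C#C[Si](C)(C)C
Why: Acylation of a lithium acetylide by a Weinreb amide; the chelated tetrahedral intermediate survives until the quench, so no tertiary alcohol forms, and the silyl cap together with the cold quench prevents conjugate addition of the released amine to the ynone.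

Step 8
Reactants: 12 11,11'-(2',3',4,5-tetramethoxy[1,1'-biphenyl]-2,5'-diyl)bis[1-(trimethylsilyl)undec-1-yn-3-one]
Product: 13 2',3',4,5-tetramethoxy-2,5'-bis(8-{2-[(trimethylsilyl)ethynyl]-1,3-dioxolan-2-yl}octyl)-1,1'-biphenyl
Conditions: Me3SiOCH2CH2OSiMe3, Me3SiOTf (cat.), CH2Cl2, −78 → −20 °C; pyridine quench
Reagents that add atoms: 1,2-bis(trimethylsilyloxy)ethane, C[Si](C)(C)OCCO[Si](C)(C)C
Why: Silyl-triflate-catalysed ketalisation with the bis(silyl) ether of the diol, driven irreversibly by formation of the disiloxane at low temperature without water; the trimethylsilyl group shields the β-carbon, so the conjugate addition of the diol that troubles terminal ynones is suppressed, and the aryl methyl ethers are inert.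

Step 9
Reactants: 13 2',3',4,5-tetramethoxy-2,5'-bis(8-{2-[(trimethylsilyl)ethynyl]-1,3-dioxolan-2-yl}octyl)-1,1'-biphenyl
Product: 14 2,5'-bis[8-(2-ethynyl-1,3-dioxolan-2-yl)octyl]-2',3',4,5-tetramethoxy-1,1'-biphenyl
Conditions: K2CO3 (cat.), MeOH/THF, rt
Reagents that add atoms: none
Why: Base-catalysed methanolysis of the alkynyl C–Si bond; the dioxolanes are stable to base and the terminal alkynes needed for the oxidation are set free.

Step 10
Reactants: 14 2,5'-bis[8-(2-ethynyl-1,3-dioxolan-2-yl)octyl]-2',3',4,5-tetramethoxy-1,1'-biphenyl
Product: 17 2',3',4,5-tetramethoxy-2,5'-bis[8-(2-{[(triisopropylsilyl)oxy]ethynyl}-1,3-dioxolan-2-yl)octyl]-1,1'-biphenyl, via dilithium bis(acetylide) 15 (not isolated), via dilithium bis(ynolate) 16 (not isolated)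
Conditions: n-BuLi, THF, −78 °C; t-BuOOLi (from t-BuOOH in decane, LiN(SiMe3)2, THF, −78 °C), −78 → 0 °C; i-Pr3SiOTf, −78 °C → rt
Reagents that add atoms: tert-butyl hydroperoxide, CC(C)(C)OO; triisopropylsilyl trifluoromethanesulfonate, CC(C)[Si](OS(=O)(=O)C(F)(F)F)(C(C)C)C(C)C
Why: Oxidation of a lithium acetylide to a lithium ynolate by electrophilic oxygen transfer from t-BuOOLi, then O-silylation; oxygen is delivered to the terminal carbon, two atoms away from the quaternary ketal carbon, and the bulky silyl triflate reacts on oxygen and gives a siloxyalkyne that can be chromatographed and heated.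

Step 11
Reactants: 18 3-oxocyclobutane-1-carboxylic acid
Product: 19 3-bromocyclobutan-1-one
Conditions: HgO, Br2, MgSO4, CH2Cl2, reflux
Reagents that add atoms: bromine, BrBr
Why: Hunsdiecker-type bromodecarboxylation in the Cristol–Firth variant: the acyl hypobromite formed from the acid, HgO and Br2 loses CO2 in a radical chain and the cyclobutyl radical abstracts bromine; the ketone is tolerated.

Step 12
Reactants: 19 3-bromocyclobutan-1-one
Product: 20 cyclobut-2-en-1-one
Conditions: n-Bu3N, neat, rt, reduced pressure, distilled into a −78 °C trap; taken up in cold toluene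
Reagents that add atoms: none
Why: Amine-induced β-elimination of HBr from a β-bromo ketone (E1cB through the enolate); the volatile enone leaves the base by distillation as it forms and is kept cold and dilute, which limits its polymerisation.

Step 13
Reactants: 17 2',3',4,5-tetramethoxy-2,5'-bis[8-(2-{[(triisopropylsilyl)oxy]ethynyl}-1,3-dioxolan-2-yl)octyl]-1,1'-biphenyl; 20 cyclobut-2-en-1-one (two molecules are incorporated, one per siloxyalkyne)
Product: 25 2,5'-bis[8-(2-{2-hydroxy-6-[(triisopropylsilyl)oxy]phenyl}-1,3-dioxolan-2-yl)octyl]-2',3',4,5-tetramethoxy-1,1'-biphenyl, via vinylketene 21 (not isolated), via bis(vinylcyclobutenone) 22 (not isolated), via bis(dienylketene) 23 (not isolated), via bis(cyclohexadienone) 24 (not isolated)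
Conditions: 20 (6 equiv, slow addition as a cold toluene solution), toluene, sealed vessel, 80 °C, then 110 °C
Reagents that add atoms: cyclobut-2-en-1-one (the second molecule of 20; the first is counted among the reactants), O=C1CC=C1
Why: Proposed new method: the closest known reaction type is the thermal Danheiser benzannulation of cyclobutenones with trialkylsiloxyalkynes, which here has to run twice on one substrate (one molecule of 20 per alkyne, so that 25 is the 1:2 adduct of 17 and 20 with no atom lost), with the unsubstituted cyclobutenone and with an alkyne whose other substituent is a fully substituted ketal carbon. On heating, 20 opens by 4π electrocyclic ring opening to vinylketene 21, whose C=C=O unit adds to each siloxyalkyne by (2+2) cycloaddition to give the 4-vinylcyclobutenone units of 22; these reopen (4π) to the dienylketenes 23, which close to the cyclohexa-2,4-dienones 24 and tautomerise to the phenols of 25. Rings C and D are thus each closed by a thermally allowed disrotatory 6π electrocyclisation, after the two new skeletal bonds of each ring, C(OH)–C(ketal-bearing) and C(OSi)–CH, have been made in the cycloaddition; the bond made in the closure itself, C(OH)–CH, only restores the bond of 20 that was broken in its ring opening. The one selectivity needed is the orientation of the ketene–alkyne cycloaddition, and the substrate secures it: donation from oxygen makes the ketal-bearing alkyne carbon the nucleophilic end, which bonds to the electrophilic ketene carbonyl carbon, so that hydroxyl, ketal-bearing carbon and silyloxy carbon become contiguous. No stereocentre has to be controlled, because the sp3 carbons of 22 and 24 are lost again on ring opening and tautomerisation, and the ring opening of 22 is reversible, so that only the dienylketene geometry able to cyclise is drained towards 24. The triisopropylsilyl group keeps the ynol ether from rearranging to a silylketene at these temperatures, and slow addition of 20 holds the concentration of 21 low, so that ketene dimerisation and polymerisation of 20 are disfavoured against the cycloaddition. The two alkynes are far apart and react independently, so the second annulation should be no harder than the first. The ketal is inert under the neutral thermal conditions, but its bulk next to the reacting carbon is what makes the rate of the cycloaddition uncertain.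

Step 14
Reactants: 25 2,5'-bis[8-(2-{2-hydroxy-6-[(triisopropylsilyl)oxy]phenyl}-1,3-dioxolan-2-yl)octyl]-2',3',4,5-tetramethoxy-1,1'-biphenyl
Product: 27 9,9'-(2',3',4,5-tetramethoxy[1,1'-biphenyl]-2,5'-diyl)bis[1-(2,6-dihydroxyphenyl)nonan-1-one], via desilylated bis(dioxolane) 26 (not isolated)
Conditions: Bu4NF, THF, 0 °C; then 2 M HCl, rt
Reagents that add atoms: water, O
Why: Fluoride cleaves the two aryl O–Si bonds, phenoxide being a good leaving group from silicon, and on acidification the dioxolanes hydrolyse quickly because the two ortho hydroxyls stabilise the oxocarbenium ion and the product ketone is held by an intramolecular hydrogen bond; the methyl ethers are unaffected.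

Step 15
Reactants: 27 9,9'-(2',3',4,5-tetramethoxy[1,1'-biphenyl]-2,5'-diyl)bis[1-(2,6-dihydroxyphenyl)nonan-1-one]
Product: 28 9,9'-(2',3',4,5-tetrahydroxy[1,1'-biphenyl]-2,5'-diyl)bis[1-(2,6-dihydroxyphenyl)nonan-1-one]
Conditions: BBr3 (excess), CH2Cl2, −78 °C → rt; H2O, 0 °C, under argon
Reagents that add atoms: none
Why: Lewis-acid ether cleavage: BBr3 binds each methoxy oxygen and bromide removes the methyl group by SN2; enough reagent is used to saturate the four free phenols and two ketones first, the aryl ketones do not react, and hydrolysis of the borates under argon should release the catechols without oxidation.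

## Compound list

1 | 3-bromo-4,5-dimethoxybenzaldehyde | COc1cc(C=O)cc(Br)c1OC | starting material
2 | 3,4-dimethoxy-5-(4,4,5,5-tetramethyl-1,3,2-dioxaborolan-2-yl)benzaldehyde | COc1cc(C=O)cc(B2OC(C)(C)C(C)(C)O2)c1OC | intermediate
3 | 2-bromo-4,5-dimethoxybenzaldehyde | COc1cc(Br)c(C=O)cc1OC | starting material
4 | 2',3',4,5-tetramethoxy[1,1'-biphenyl]-2,5'-dicarbaldehyde | COc1cc(C=O)cc(-c2cc(OC)c(OC)cc2C=O)c1OC | intermediate
5 | 8-bromooctanoic acid | OC(=O)CCCCCCCBr | starting material
6 | (7-carboxyheptyl)triphenylphosphonium bromide | OC(=O)CCCCCCC[P+](c1ccccc1)(c1ccccc1)c1ccccc1.[Br-] | intermediate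
7 | sodium 8-(triphenylphosphoranylidene)octanoate (carboxylate ylide) | [Na+].[O-]C(=O)CCCCCCC=P(c1ccccc1)(c1ccccc1)c1ccccc1 | intermediate (not isolated)
8 | (8Z,8'Z)-9,9'-(2',3',4,5-tetramethoxy[1,1'-biphenyl]-2,5'-diyl)bis(non-8-enoic acid) | COc1cc(/C=C\CCCCCCC(=O)O)cc(-c2cc(OC)c(OC)cc2/C=C\CCCCCCC(=O)O)c1OC | intermediate
9 | 9,9'-(2',3',4,5-tetramethoxy[1,1'-biphenyl]-2,5'-diyl)dinonanoic acid | COc1cc(CCCCCCCCC(=O)O)cc(-c2cc(OC)c(OC)cc2CCCCCCCCC(=O)O)c1OC | intermediate
10 | 9,9'-(2',3',4,5-tetramethoxy[1,1'-biphenyl]-2,5'-diyl)bis[1-(1H-imidazol-1-yl)nonan-1-one] (bis(acyl imidazolide)) | COc1cc(CCCCCCCCC(=O)n3ccnc3)cc(-c2cc(OC)c(OC)cc2CCCCCCCCC(=O)n3ccnc3)c1OC | intermediate (not isolated)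
11 | 9,9'-(2',3',4,5-tetramethoxy[1,1'-biphenyl]-2,5'-diyl)bis(N-methoxy-N-methylnonanamide) | COc1cc(CCCCCCCCC(=O)N(C)OC)cc(-c2cc(OC)c(OC)cc2CCCCCCCCC(=O)N(C)OC)c1OC | intermediate
12 | 11,11'-(2',3',4,5-tetramethoxy[1,1'-biphenyl]-2,5'-diyl)bis[1-(trimethylsilyl)undec-1-yn-3-one] | COc1cc(CCCCCCCCC(=O)C#C[Si](C)(C)C)cc(-c2cc(OC)c(OC)cc2CCCCCCCCC(=O)C#C[Si](C)(C)C)c1OC | intermediate
13 | 2',3',4,5-tetramethoxy-2,5'-bis(8-{2-[(trimethylsilyl)ethynyl]-1,3-dioxolan-2-yl}octyl)-1,1'-biphenyl | COc1cc(CCCCCCCCC3(OCCO3)C#C[Si](C)(C)C)cc(-c2cc(OC)c(OC)cc2CCCCCCCCC3(OCCO3)C#C[Si](C)(C)C)c1OC | intermediate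
14 | 2,5'-bis[8-(2-ethynyl-1,3-dioxolan-2-yl)octyl]-2',3',4,5-tetramethoxy-1,1'-biphenyl | COc1cc(CCCCCCCCC3(OCCO3)C#C)cc(-c2cc(OC)c(OC)cc2CCCCCCCCC3(OCCO3)C#C)c1OC | intermediate
15 | dilithium bis(acetylide) of 14 | COc1cc(CCCCCCCCC3(OCCO3)C#C[Li])cc(-c2cc(OC)c(OC)cc2CCCCCCCCC3(OCCO3)C#C[Li])c1OC | intermediate (not isolated)
16 | dilithium bis(ynolate) derived from 14 | COc1cc(CCCCCCCCC3(OCCO3)C#CO[Li])cc(-c2cc(OC)c(OC)cc2CCCCCCCCC3(OCCO3)C#CO[Li])c1OC | intermediate (not isolated)
17 | 2',3',4,5-tetramethoxy-2,5'-bis[8-(2-{[(triisopropylsilyl)oxy]ethynyl}-1,3-dioxolan-2-yl)octyl]-1,1'-biphenyl | COc1cc(CCCCCCCCC3(OCCO3)C#CO[Si](C(C)C)(C(C)C)C(C)C)cc(-c2cc(OC)c(OC)cc2CCCCCCCCC3(OCCO3)C#CO[Si](C(C)C)(C(C)C)C(C)C)c1OC | intermediate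
18 | 3-oxocyclobutane-1-carboxylic acid | O=C1CC(C(=O)O)C1 | starting material
19 | 3-bromocyclobutan-1-one | O=C1CC(Br)C1 | intermediate
20 | cyclobut-2-en-1-one | O=C1CC=C1 | intermediate
21 | buta-1,3-dien-1-one (vinylketene) | C=CC=C=O | intermediate (not isolated)
22 | bis(vinylcyclobutenone): each dioxolane C2 carries a 3-ethenyl-4-oxo-2-[(triisopropylsilyl)oxy]cyclobut-1-en-1-yl group | COc1cc(CCCCCCCCC3(OCCO3)C4=C(O[Si](C(C)C)(C(C)C)C(C)C)C(C=C)C4=O)cc(-c2cc(OC)c(OC)cc2CCCCCCCCC3(OCCO3)C4=C(O[Si](C(C)C)(C(C)C)C(C)C)C(C=C)C4=O)c1OC | intermediate (not isolated)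
23 | bis(dienylketene): each dioxolane C2 carries a (3E)-1-oxo-3-[(triisopropylsilyl)oxy]hexa-1,3,5-trien-2-yl group, the vinyl group being cis to the ketene-bearing carbon | COc1cc(CCCCCCCCC3(OCCO3)C(=C=O)/C(O[Si](C(C)C)(C(C)C)C(C)C)=C\C=C)cc(-c2cc(OC)c(OC)cc2CCCCCCCCC3(OCCO3)C(=C=O)/C(O[Si](C(C)C)(C(C)C)C(C)C)=C\C=C)c1OC | intermediate (not isolated)
24 | bis(cyclohexadienone): each dioxolane C2 carries a 6-oxo-2-[(triisopropylsilyl)oxy]cyclohexa-1,3-dien-1-yl group | COc1cc(CCCCCCCCC3(OCCO3)C4=C(O[Si](C(C)C)(C(C)C)C(C)C)C=CCC4=O)cc(-c2cc(OC)c(OC)cc2CCCCCCCCC3(OCCO3)C4=C(O[Si](C(C)C)(C(C)C)C(C)C)C=CCC4=O)c1OC | intermediate (not isolated)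
25 | 2,5'-bis[8-(2-{2-hydroxy-6-[(triisopropylsilyl)oxy]phenyl}-1,3-dioxolan-2-yl)octyl]-2',3',4,5-tetramethoxy-1,1'-biphenyl | COc1cc(CCCCCCCCC3(OCCO3)c4c(O)cccc4O[Si](C(C)C)(C(C)C)C(C)C)cc(-c2cc(OC)c(OC)cc2CCCCCCCCC3(OCCO3)c4c(O)cccc4O[Si](C(C)C)(C(C)C)C(C)C)c1OC | intermediate
26 | 2,5'-bis{8-[2-(2,6-dihydroxyphenyl)-1,3-dioxolan-2-yl]octyl}-2',3',4,5-tetramethoxy-1,1'-biphenyl | COc1cc(CCCCCCCCC3(OCCO3)c4c(O)cccc4O)cc(-c2cc(OC)c(OC)cc2CCCCCCCCC3(OCCO3)c4c(O)cccc4O)c1OC | intermediate (not isolated)
27 | 9,9'-(2',3',4,5-tetramethoxy[1,1'-biphenyl]-2,5'-diyl)bis[1-(2,6-dihydroxyphenyl)nonan-1-one] | COc1cc(CCCCCCCCC(=O)c3c(O)cccc3O)cc(-c2cc(OC)c(OC)cc2CCCCCCCCC(=O)c3c(O)cccc3O)c1OC | intermediate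
28 | 9,9'-(2',3',4,5-tetrahydroxy[1,1'-biphenyl]-2,5'-diyl)bis[1-(2,6-dihydroxyphenyl)nonan-1-one] (CNP0305015.0) | O=C(CCCCCCCCc1cc(O)c(O)c(-c2cc(O)c(O)cc2CCCCCCCCC(=O)c2c(O)cccc2O)c1)c1c(O)cccc1O | target

## Step count and least certain steps

Total step count: 15. Longest linear sequence: 12 steps (steps 1, 2, 4 to 10 and 13 to 15); steps 3, 11 and 12 are side branches.

**Step 13 (key step, the one proposed new method).**
- What may go wrong: polymerisation of 20 and dimerisation of 21 may outrun the cycloaddition, because the reacting alkyne carbon sits next to a quaternary ketal carbon.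
- The second annulation may stall after the first, leaving half-annulated material.
- The new, hindered phenols may be acylated by excess 21; a brief basic methanolysis before step 14 would cleave such esters.
- Prolonged heating may move silicon from oxygen to carbon in unreacted 17.
- Fallback, by known chemistry and without the benzannulation: it sets out from 11. Commercial 1,3-bis(methoxymethoxy)benzene is lithiated between its two acetal oxygens with n-BuLi (directed ortho-metalation) to 2,6-bis(methoxymethoxy)phenyllithium F1. F1 acylates both Weinreb amide groups of 11 to give 9,9'-(2',3',4,5-tetramethoxy[1,1'-biphenyl]-2,5'-diyl)bis{1-[2,6-bis(methoxymethoxy)phenyl]nonan-1-one} F2. Methanolic HCl then removes the four methoxymethyl groups, and the route is rejoined at 27.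

**Step 10.**
- What may go wrong: oxygen transfer may be incomplete on one or both arms, since an acetylide with two α-oxygens is a weakened nucleophile and the peroxide decomposes as the mixture warms.
- The silyl triflate may be consumed by the alkoxide by-product, or may open a dioxolane as a Lewis acid.
- Fallback: it sets out from 14. The terminal alkynes are treated with the trivalent iodine reagent [hydroxy(tosyloxy)iodo]benzene over a desiccant to give the bis[alkynyl(phenyl)iodonium] bis(4-toluenesulfonate) F3. Under CuOTf catalysis in acetonitrile F3 collapses, with loss of iodobenzene, to the bis(alkynyl 4-toluenesulfonate) F4. Methyllithium attacks sulfur in F4 and releases the bis(ynolate) 16, which is silylated as in step 10 to give 17.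

**Step 12.**
- What may go wrong: 20 may be lost through polymerisation and volatility during the distillation, and amine salt carried over would protonate 17 in the next step.
- Fallback: it sets out from 17 and does without 20. Commercial (E)-but-2-enoyl chloride and triethylamine are added slowly to hot 17; 1,4-dehydrochlorination generates 21 in the flask, and the sequence rejoins the route at 21 and runs on through 22 to 24 to give 25. It makes no compound outside the list (F0).

## Further compounds

F1 | step 13 | 2,6-bis(methoxymethoxy)phenyllithium | [Li]c1c(OCOC)cccc1OCOC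
F2 | step 13 | 9,9'-(2',3',4,5-tetramethoxy[1,1'-biphenyl]-2,5'-diyl)bis{1-[2,6-bis(methoxymethoxy)phenyl]nonan-1-one} | COc1cc(CCCCCCCCC(=O)c3c(OCOC)cccc3OCOC)cc(-c2cc(OC)c(OC)cc2CCCCCCCCC(=O)c3c(OCOC)cccc3OCOC)c1OC
F3 | step 10 | bis[alkynyl(phenyl)iodonium] bis(4-toluenesulfonate) of 14 | COc1cc(CCCCCCCCC3(OCCO3)C#C[I+]c4ccccc4)cc(-c2cc(OC)c(OC)cc2CCCCCCCCC3(OCCO3)C#C[I+]c4ccccc4)c1OC.Cc1ccc(cc1)S(=O)(=O)[O-].Cc1ccc(cc1)S(=O)(=O)[O-]
F4 | step 10 | bis(alkynyl 4-toluenesulfonate) derived from 14 | COc1cc(CCCCCCCCC3(OCCO3)C#COS(=O)(=O)c4ccc(C)cc4)cc(-c2cc(OC)c(OC)cc2CCCCCCCCC3(OCCO3)C#COS(=O)(=O)c4ccc(C)cc4)c1OC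
F0 | step 12 | none | none
A1 | alternative 1 | (Z,Z)-bis(styrene) octabenzyl ether of the target skeleton | O=C(CCCCCC/C=C\c1cc(OCc2ccccc2)c(OCc2ccccc2)c(-c2cc(OCc3ccccc3)c(OCc3ccccc3)cc2/C=C\CCCCCCC(=O)c2c(OCc3ccccc3)cccc2OCc2ccccc2)c1)c1c(OCc2ccccc2)cccc1OCc1ccccc1
A2 | alternative 1 | 1-[2,6-bis(benzyloxy)phenyl]-8-(triphenylphosphoranylidene)octan-1-one (keto ylide) | O=C(CCCCCCC=P(c1ccccc1)(c1ccccc1)c1ccccc1)c1c(OCc2ccccc2)cccc1OCc1ccccc1
A3 | alternative 1 | 2',3',4,5-tetrakis(benzyloxy)[1,1'-biphenyl]-2,5'-dicarbaldehyde | O=Cc1cc(OCc2ccccc2)c(OCc2ccccc2)c(-c2cc(OCc3ccccc3)c(OCc3ccccc3)cc2C=O)c1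
A4 | alternative 2 | 2-[9-(tert-butyldimethylsilyloxy)nonyl]-4,8,9-trimethoxy-6H-benzo[c]chromen-6-one | COc1cc(CCCCCCCCCO[Si](C)(C)C(C)(C)C)cc2c1OC(=O)c1cc(OC)c(OC)cc12
A5 | alternative 2 | 6-[9-(tert-butyldimethylsilyloxy)nonyl]-8-methoxy-3-nitro-2H-chromen-2-one | COc1cc(CCCCCCCCCO[Si](C)(C)C(C)(C)C)cc2cc([N+](=O)[O-])c(=O)oc12
A6 | alternative 2 | 2,3-dimethoxybuta-1,3-diene | COC(=C)C(=C)OC
A7 | alternative 3 | octapivalate of the target | CC(C)(C)C(=O)Oc1cccc(OC(=O)C(C)(C)C)c1C(=O)CCCCCCCCc1cc(OC(=O)C(C)(C)C)c(OC(=O)C(C)(C)C)c(-c2cc(OC(=O)C(C)(C)C)c(OC(=O)C(C)(C)C)cc2CCCCCCCCC(=O)c2c(OC(=O)C(C)(C)C)cccc2OC(=O)C(C)(C)C)c1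
A8 | alternative 3 | 3,3'-[2',3',4,5-tetrakis(pivaloyloxy)[1,1'-biphenyl]-2,5'-diyl]dipropanoic acid | OC(=O)CCc1cc(OC(=O)C(C)(C)C)c(OC(=O)C(C)(C)C)c(-c2cc(OC(=O)C(C)(C)C)c(OC(=O)C(C)(C)C)cc2CCC(=O)O)c1
A9 | alternative 3 | 8-[2,6-bis(pivaloyloxy)phenyl]-8-oxooctanoic acid | CC(C)(C)C(=O)Oc1cccc(OC(=O)C(C)(C)C)c1C(=O)CCCCCCC(=O)O
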